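**Retrosynthetic overview**

1. The target is a trans-2,3-diaryl-2,3-dihydro-1,4-benzodioxine with an (E)-styryl arm at C-6. Its two 3,5-dihydroxyphenyl rings (on C-3 and at the stilbene end) are both traced to one aldehyde, 3,5-bis(methoxymethoxy)benzaldehyde, used twice.
2. Three disconnections are made in one operation: C-2–C-3 (α-aryloxybenzyl carbanion + aldehyde), O-4–C-4a (the alkoxide so formed displaces an aryl fluoride) and the stilbene C=C (Horner–Wadsworth–Emmons). The precursor is a single 2-fluoroaryl benzyl ether phosphonate.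
3. Enabling feature: C-4a, which must receive O-4, is ortho to C-8a–O-1, and O-1 carries the future C-2 as an ArO–CH2–Ar group that can be lithiated. The alkoxide born on C-3 is therefore held six atoms from a C-4a–F bond, while C-6, para to O-1, bears a CH2P(O)(OEt)2 group whose carbanion takes the second aldehyde.
4. Ring order: all four benzene rings are bought; the dioxane ring is the only ring formed (step 7).
5. Stereochemistry: C-2 becomes a para-hydroxybenzylic ether carbon and is equilibrated to trans after deprotection (step 8). C-3 is configurationally fixed, and the (2S,3S) enantiomer is obtained by separating the trans racemate (step 9).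

Key step: step 7

Remark: C-2 is taken to be epimerisable under acid once the catechol is free and C-3 is not; the annulation is not assumed to be enantioselective, so the absolute configuration rests on the separation in step 9.

**Route**

Step 1
Reactants: 1 3,4-dihydroxybenzaldehyde
Product: 2 2,2-diphenyl-1,3-benzodioxole-5-carbaldehyde
Conditions: Ph2CCl2 (1.2 equiv), K2CO3, MeCN, 60 °C
Reagents that add atoms: dichlorodiphenylmethane ClC(Cl)(c1ccccc1)c1ccccc1
Why: Ketalisation of a catechol: dichlorodiphenylmethane ionises to the chlorodiphenylmethyl cation and alkylates both neighbouring phenoxides in turn, giving a diphenylmethylene ketal that withstands alkyllithiums and hot alkoxide and falls to dilute acid.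

Step 2
Reactants: 2 2,2-diphenyl-1,3-benzodioxole-5-carbaldehyde
Product: 3 (2,2-diphenyl-1,3-benzodioxol-5-yl)methanol
Conditions: NaBH4, MeOH–THF, 0 °C
Reagents that add atoms: none
Why: Hydride reduction: NaBH4 reduces the aryl aldehyde to the benzylic alcohol and leaves the ketal untouched.

Step 3
Reactants: 3 (2,2-diphenyl-1,3-benzodioxol-5-yl)methanol; 4 3-fluoro-4-hydroxybenzaldehyde
Product: 5 4-[(2,2-diphenyl-1,3-benzodioxol-5-yl)methoxy]-3-fluorobenzaldehyde
Conditions: PPh3, diisopropyl azodicarboxylate, THF, 0 to 20 °C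
Reagents that add atoms: none
Why: Mitsunobu etherification: the acidic phenol of 4 (para-formyl, ortho-fluoro) is alkylated by the activated primary benzylic alcohol 3 without a labile benzylic halide, and the aldehyde is inert to the reagents.

Step 4
Reactants: 5 4-[(2,2-diphenyl-1,3-benzodioxol-5-yl)methoxy]-3-fluorobenzaldehyde
Product: 6 {4-[(2,2-diphenyl-1,3-benzodioxol-5-yl)methoxy]-3-fluorophenyl}methanol
Conditions: NaBH4, MeOH–THF, 0 °C
Reagents that add atoms: none
Why: Hydride reduction of the aryl aldehyde with NaBH4, which leaves the aryl fluoride, the benzyl aryl ether and the ketal unchanged.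

Step 5
Reactants: 6 {4-[(2,2-diphenyl-1,3-benzodioxol-5-yl)methoxy]-3-fluorophenyl}methanol
Product: 8 diethyl ({4-[(2,2-diphenyl-1,3-benzodioxol-5-yl)methoxy]-3-fluorophenyl}methyl)phosphonate, via benzylic bromide 7 (not isolated)
Conditions: CBr4, PPh3, CH2Cl2, 0 °C; then P(OEt)3, neat, 110 °C
Reagents that add atoms: triethyl phosphite CCOP(OCC)OCC
Why: Appel bromination under neutral conditions followed by a Michaelis–Arbuzov reaction of the reactive para-alkoxybenzylic bromide with P(OEt)3, a sequence free of the acid that would ionise the benzylic aryl ether or the ketal.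

Step 6
Reactants: 9 3,5-dihydroxybenzaldehyde
Product: 10 3,5-bis(methoxymethoxy)benzaldehyde
Conditions: MeOCH2Cl (2.5 equiv), i-Pr2NEt, CH2Cl2, 0 to 20 °C
Reagents that add atoms: chloromethyl methyl ether COCCl
Why: Acetal protection: both phenols are alkylated by chloromethyl methyl ether in the presence of a hindered amine to give methoxymethyl ethers, stable to the carbanions and alkoxides of step 7 and removable with dilute acid.

Step 7
Reactants: 8 diethyl ({4-[(2,2-diphenyl-1,3-benzodioxol-5-yl)methoxy]-3-fluorophenyl}methyl)phosphonate; 10 3,5-bis(methoxymethoxy)benzaldehyde (2.2 equiv)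
Product: 13 3-[3,5-bis(methoxymethoxy)phenyl]-6-{(E)-2-[3,5-bis(methoxymethoxy)phenyl]ethenyl}-2-(2,2-diphenyl-1,3-benzodioxol-5-yl)-2,3-dihydro-1,4-benzodioxine (cis and trans racemates), via dilithio dianion 11 (not isolated), via dilithium bis-alkoxide 12 (not isolated)
Conditions: n-BuLi (1.0 equiv), THF, −78 °C; t-BuLi (1.1 equiv), −78 °C; 10 (2.2 equiv), −78 to 0 °C; then KOt-Bu (1.0 equiv), DMPU, 80 °C, argon
Reagents that add atoms: none
Why: Proposed new method: n-BuLi deprotonates the phosphonate CH2 and t-BuLi then the ArO–CH2–Ar carbon, which is activated by the ether oxygen and the benzodioxole ring, to give dianion 11; each carbanion adds to one molecule of 10 (12), and on heating with potassium counter-ions the β-oxido phosphonate collapses to the (E)-alkene while the secondary alkoxide displaces the ortho fluoride. The closest known reactions are the α-lithiation of aryl benzyl ethers with t-BuLi at −78 °C with trapping by aldehydes, the Horner–Wadsworth–Emmons olefination with benzylphosphonates and the cyclisation of alkoxides onto non-activated 2-fluoroaryl ethers; new is their union on one dianion and the use of the sequence as a [4+2] annulation to a 1,4-benzodioxine ring. The dioxane ring closes by ipso addition–elimination (SNAr, formally 6-exo-trig) at the fluorine-bearing carbon, the only aryl carbon the alkoxide can reach. Neither new stereocentre is controlled in this step: C-2 and C-3 arise as cis and trans racemates, C-2 is set later by thermodynamic equilibration (step 8) and the enantiomers are parted in step 9. The step therefore needs only site selectivity in the second metalation, secured by the first carbanion, which makes its own ring electron-rich and so shuts off lithiation next to fluorine, and by the low temperature, which holds back the [1,2]-Wittig shift of the α-lithio ether; E-selectivity follows from reversible addition of the aryl-stabilised phosphonate carbanion.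

Step 8
Reactants: 13 protected benzodioxine stilbene (cis and trans racemates)
Product: 14 (2RS,3RS)-2-(3,4-dihydroxyphenyl)-3-(3,5-dihydroxyphenyl)-6-[(E)-2-(3,5-dihydroxyphenyl)ethenyl]-2,3-dihydro-1,4-benzodioxine (trans racemate)
Conditions: HCl (2 M), MeOH–THF, 40 °C, argon; evaporation; then TsOH·H2O (10 mol %), MeCN, 4 Å molecular sieves, 40 °C
Reagents that add atoms: none
Why: Acetal hydrolysis removes the four methoxymethyl ethers and the diphenylmethylene ketal, and the catalytic-acid stage in a non-nucleophilic solvent reversibly ionises the C-2–O-1 bond, now para-hydroxybenzylic, so that C-2 should equilibrate to the diequatorial trans arrangement while C-3, whose 3,5-dihydroxyphenyl group cannot stabilise a cation, keeps its configuration.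

Step 9
Reactants: 14 trans racemate
Product: 15 (2S,3S)-2-(3,4-dihydroxyphenyl)-3-(3,5-dihydroxyphenyl)-6-[(E)-2-(3,5-dihydroxyphenyl)ethenyl]-2,3-dihydro-1,4-benzodioxine
Conditions: preparative HPLC on immobilised amylose tris(3,5-dimethylphenylcarbamate), hexane–EtOH–CF3CO2H, 20 °C
Reagents that add atoms: none
Why: Resolution of enantiomers on a polysaccharide carbamate chiral stationary phase, a standard way to part enantiomeric polyphenols; no bond is made or broken, and the (2S,3S) fraction is to be assigned by electronic circular dichroism against the calculated curve.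

**Compound list**

1 | 3,4-dihydroxybenzaldehyde | O=Cc1ccc(O)c(O)c1 | starting material
2 | 2,2-diphenyl-1,3-benzodioxole-5-carbaldehyde | O=Cc1ccc2OC(c3ccccc3)(c3ccccc3)Oc2c1 | intermediate
3 | (2,2-diphenyl-1,3-benzodioxol-5-yl)methanol | OCc1ccc2OC(c3ccccc3)(c3ccccc3)Oc2c1 | intermediate
4 | 3-fluoro-4-hydroxybenzaldehyde | O=Cc1ccc(O)c(F)c1 | starting material
5 | 4-[(2,2-diphenyl-1,3-benzodioxol-5-yl)methoxy]-3-fluorobenzaldehyde | O=Cc1ccc(OCc2ccc3OC(c4ccccc4)(c4ccccc4)Oc3c2)c(F)c1 | intermediate
6 | {4-[(2,2-diphenyl-1,3-benzodioxol-5-yl)methoxy]-3-fluorophenyl}methanol | OCc1ccc(OCc2ccc3OC(c4ccccc4)(c4ccccc4)Oc3c2)c(F)c1 | intermediate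
7 | 5-{[4-(bromomethyl)-2-fluorophenoxy]methyl}-2,2-diphenyl-1,3-benzodioxole | BrCc1ccc(OCc2ccc3OC(c4ccccc4)(c4ccccc4)Oc3c2)c(F)c1 | intermediate (not isolated)
8 | diethyl ({4-[(2,2-diphenyl-1,3-benzodioxol-5-yl)methoxy]-3-fluorophenyl}methyl)phosphonate | CCOP(=O)(OCC)Cc1ccc(OCc2ccc3OC(c4ccccc4)(c4ccccc4)Oc3c2)c(F)c1 | intermediate
9 | 3,5-dihydroxybenzaldehyde | O=Cc1cc(O)cc(O)c1 | starting material
10 | 3,5-bis(methoxymethoxy)benzaldehyde | COCOc1cc(C=O)cc(OCOC)c1 | intermediate
11 | dilithium salt of the dianion of 8 (carbanions at the P–CH and the O–CH carbons) | [Li+].[Li+].CCOP(=O)(OCC)[CH-]c1ccc(O[CH-]c2ccc3OC(c4ccccc4)(c4ccccc4)Oc3c2)c(F)c1 | intermediate (not isolated)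
12 | dilithium bis-alkoxide from 11 and two molecules of 10 (mixture of diastereomers, stereocentres not defined) | [Li+].[Li+].CCOP(=O)(OCC)C(C([O-])c1cc(OCOC)cc(OCOC)c1)c1ccc(OC(C([O-])c2cc(OCOC)cc(OCOC)c2)c2ccc3OC(c4ccccc4)(c4ccccc4)Oc3c2)c(F)c1 | intermediate (not isolated)
13 | 3-[3,5-bis(methoxymethoxy)phenyl]-6-{(E)-2-[3,5-bis(methoxymethoxy)phenyl]ethenyl}-2-(2,2-diphenyl-1,3-benzodioxol-5-yl)-2,3-dihydro-1,4-benzodioxine (cis and trans racemates; C-2 and C-3 not defined) | COCOc1cc(OCOC)cc(/C=C/c2ccc3c(c2)OC(c2cc(OCOC)cc(OCOC)c2)C(c2ccc4OC(c5ccccc5)(c5ccccc5)Oc4c2)O3)c1 | intermediate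
14 | (2RS,3RS)-2-(3,4-dihydroxyphenyl)-3-(3,5-dihydroxyphenyl)-6-[(E)-2-(3,5-dihydroxyphenyl)ethenyl]-2,3-dihydro-1,4-benzodioxine (trans racemate, both enantiomers written) | Oc1cc(O)cc(/C=C/c2ccc3c(c2)O[C@@H](c2cc(O)cc(O)c2)[C@H](c2ccc(O)c(O)c2)O3)c1.Oc1cc(O)cc(/C=C/c2ccc3c(c2)O[C@H](c2cc(O)cc(O)c2)[C@@H](c2ccc(O)c(O)c2)O3)c1 | intermediate
15 | (2S,3S)-2-(3,4-dihydroxyphenyl)-3-(3,5-dihydroxyphenyl)-6-[(E)-2-(3,5-dihydroxyphenyl)ethenyl]-2,3-dihydro-1,4-benzodioxine | Oc1cc(O)cc(/C=C/c2ccc3c(c2)O[C@@H](c2cc(O)cc(O)c2)[C@H](c2ccc(O)c(O)c2)O3)c1 | target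

**Step count and risks**

Total step count: 9. Longest linear sequence: 8 steps (steps 1, 2, 3, 4, 5, 7, 8 and 9, from 3,4-dihydroxybenzaldehyde).

Steps most likely to fail:

1. Step 7 (the labelled step). The second metalation may stop short or be misdirected in the presence of the lithiated phosphonate, and the two carbanion sites may exchange protons on warming. The α-lithio ether may undergo a [1,2]-Wittig shift, and in the hot stage the alkoxide may expel the neighbouring phenoxide (epoxide formation) in competition with fluoride displacement. The fallback sets out from 6 and returns to the route at 13. With the hydroxyl masked in situ as its lithium alkoxide (n-BuLi), 6 is lithiated at the ArO–CH2 carbon with t-BuLi (THF, −78 °C) and trapped with one equivalent of 10 to give, after protonation, the diol 1-[3,5-bis(methoxymethoxy)phenyl]-2-(2,2-diphenyl-1,3-benzodioxol-5-yl)-2-[2-fluoro-4-(hydroxymethyl)phenoxy]ethanol F1, which is isolated. Ring closure is then run as a separate SNAr step (KOt-Bu, DMPU, 80 °C; the primary alkoxide cannot reach the C–F carbon) to the benzodioxine methanol F2. Appel bromination should give the benzylic bromide F3, a Michaelis–Arbuzov reaction with P(OEt)3 the phosphonate F4, and Horner–Wadsworth–Emmons olefination of F4 with 10 (NaH, THF, 0 to 20 °C) gives 13. Each operation is a known reaction on a neutral or singly metalated substrate, and the olefination no longer shares a flask with the annulation.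

2. Step 8. The dioxane ring may be lost by solvolysis at the para-hydroxybenzylic C-2–O-1 bond, and the electron-rich stilbene and resorcinol rings may oligomerise under acid while the acetals are removed and C-2 is equilibrated. The fallback sets out from 13 and returns at 14. 13 is deprotected with HCl in MeOH–THF at 20 °C only until the acetals are gone, and the crude phenol mixture is acetylated at once (Ac2O, pyridine, DMAP). The hexaacetate F5 (cis and trans racemates) is freed from ring-opened and oligomeric material by chromatography on silica. K2CO3 in degassed MeOH (20 to 40 °C) then removes the acetates and, through the phenoxide of the catechol ring, opens the C-2–O-1 bond reversibly to the para-quinone methide, whose re-closure (oxa-Michael addition) should funnel the cis isomer into trans 14. The equilibration thus runs through the quinone methide under base instead of the benzylic cation under acid.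

3. Step 9. The enantiomers of the hexaphenol may overlap or tail on the chiral phase, so that the (2S,3S) fraction is not obtained pure. The fallback sets out from 14 and returns at 15. All six phenols are carbamoylated with (S)-1-phenylethyl isocyanate (Et3N, THF) to give a pair of diastereomers, the (2S,3S) hexakis-carbamate F6 and the (2R,3R) hexakis-carbamate F7. These are separated by crystallisation or chromatography on silica, and K2CO3 in MeOH (E1cB cleavage of the aryl carbamates) releases 15 from F6. Separation thus rests on covalent diastereomers instead of a chiral stationary phase.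

**Further compounds**

F1 | step 7 | 1-[3,5-bis(methoxymethoxy)phenyl]-2-(2,2-diphenyl-1,3-benzodioxol-5-yl)-2-[2-fluoro-4-(hydroxymethyl)phenoxy]ethanol (racemic, both diastereomers) | OCc1ccc(OC(C(O)c2cc(OCOC)cc(OCOC)c2)c2ccc3OC(c4ccccc4)(c4ccccc4)Oc3c2)c(F)c1
F2 | step 7 | {3-[3,5-bis(methoxymethoxy)phenyl]-2-(2,2-diphenyl-1,3-benzodioxol-5-yl)-2,3-dihydro-1,4-benzodioxin-6-yl}methanol (cis and trans racemates) | OCc1ccc2c(c1)OC(c1cc(OCOC)cc(OCOC)c1)C(c1ccc3OC(c4ccccc4)(c4ccccc4)Oc3c1)O2
F3 | step 7 | 6-(bromomethyl)-3-[3,5-bis(methoxymethoxy)phenyl]-2-(2,2-diphenyl-1,3-benzodioxol-5-yl)-2,3-dihydro-1,4-benzodioxine (cis and trans racemates) | BrCc1ccc2c(c1)OC(c1cc(OCOC)cc(OCOC)c1)C(c1ccc3OC(c4ccccc4)(c4ccccc4)Oc3c1)O2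
F4 | step 7 | diethyl ({3-[3,5-bis(methoxymethoxy)phenyl]-2-(2,2-diphenyl-1,3-benzodioxol-5-yl)-2,3-dihydro-1,4-benzodioxin-6-yl}methyl)phosphonate (cis and trans racemates) | CCOP(=O)(OCC)Cc1ccc2c(c1)OC(c1cc(OCOC)cc(OCOC)c1)C(c1ccc3OC(c4ccccc4)(c4ccccc4)Oc3c1)O2
F5 | step 8 | hexaacetate of the deprotected benzodioxine stilbene (cis and trans racemates; C-2 and C-3 not defined) | CC(=O)Oc1cc(OC(C)=O)cc(/C=C/c2ccc3c(c2)OC(c2cc(OC(C)=O)cc(OC(C)=O)c2)C(c2ccc(OC(C)=O)c(OC(C)=O)c2)O3)c1
F6 | step 9 | (2S,3S)-benzodioxine stilbene hexakis{N-[(1S)-1-phenylethyl]carbamate} | c1(OC(=O)N[C@@H](C)c7ccccc7)cc(OC(=O)N[C@@H](C)c7ccccc7)cc(/C=C/c2ccc3c(c2)O[C@@H](c2cc(OC(=O)N[C@@H](C)c7ccccc7)cc(OC(=O)N[C@@H](C)c7ccccc7)c2)[C@H](c2ccc(OC(=O)N[C@@H](C)c7ccccc7)c(OC(=O)N[C@@H](C)c7ccccc7)c2)O3)c1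
F7 | step 9 | (2R,3R)-benzodioxine stilbene hexakis{N-[(1S)-1-phenylethyl]carbamate} | c1(OC(=O)N[C@@H](C)c7ccccc7)cc(OC(=O)N[C@@H](C)c7ccccc7)cc(/C=C/c2ccc3c(c2)O[C@H](c2cc(OC(=O)N[C@@H](C)c7ccccc7)cc(OC(=O)N[C@@H](C)c7ccccc7)c2)[C@@H](c2ccc(OC(=O)N[C@@H](C)c7ccccc7)c(OC(=O)N[C@@H](C)c7ccccc7)c2)O3)c1
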